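**Retrosynthetic overview**
1. Target 19 ⇐ removal of four MOM groups from the (3R)-isoflavanone 18; no ring is formed after the key step.
2. Key disconnection C3–C1′: racemic 3-bromochromanone 10 (an enolonium equivalent at C3) + arylzinc 17 of ring B, joined enantioconvergently under NiCl2·glyme/chiral pybox; this step sets C3.
3. 10 ⇐ chromanone 8 ⇐ oxa-Michael closure of ring C from aryl vinyl ketone 7 ⇐ salicylaldehyde 5 ⇐ phenol 4 ⇐ 2-methylresorcinol 1 (C–H borylation/oxidation para to the methyl fixes the 6-methyl pattern by symmetry).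
4. 17 ⇐ aryl bromide 15 ⇐ 4,6-dibromoresorcinol 11 + geranyl bromide 13 (mono Br/Li exchange, copper-mediated allylation).
5. Ring order: rings A and B are bought as benzenes; ring C is the only ring made (step 5).

Assumption: the SMILES is read as the (3R) enantiomer with an (E)-geranyl chain; 1, 11 and 13 are taken as commercial.

**Step 1**
Reactants: 1 2-methylresorcinol
Product: 2 1,3-bis(methoxymethoxy)-2-methylbenzene
Conditions: NaH (2.4 equiv), MOMCl (2.4 equiv), DMF, 0 °C → rt
Reagents that add atoms: chloromethyl methyl ether (MOMCl), COCCl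
Why: Williamson-type O-alkylation of both phenoxides gives acetal ethers that tolerate every later base and organometallic step.

**Step 2**
Reactants: 2 1,3-bis(methoxymethoxy)-2-methylbenzene
Product: 4 3,5-bis(methoxymethoxy)-4-methylphenol, via arylboronic ester 3 (not isolated)
Conditions: [Ir(OMe)(cod)]2 (1.5 mol%), 4,4′-di-tert-butyl-2,2′-bipyridine (3 mol%), B2pin2 (1.0 equiv), THF, 80 °C; then 30% H2O2, aq. NaOH, 0 °C
Reagents that add atoms: hydrogen peroxide, OO
Why: Sterically controlled iridium-catalysed C–H borylation (Hartwig–Miyaura type) goes to C5, the only C–H with no ortho substituent, and one-pot boronate oxidation puts the new oxygen para to the methyl, so both remaining ring positions are equivalent.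

**Step 3**
Reactants: 4 3,5-bis(methoxymethoxy)-4-methylphenol
Product: 5 6-hydroxy-2,4-bis(methoxymethoxy)-3-methylbenzaldehyde
Conditions: MgCl2 (2 equiv), Et3N (4 equiv), (CH2O)n (6 equiv), THF, reflux
Reagents that add atoms: paraformaldehyde (as formaldehyde), C=O
Why: Casnati–Skattebøl magnesium-phenoxide ortho-formylation reacts only ortho to the free phenol, and either ortho position gives the same aldehyde.

**Step 4**
Reactants: 5 6-hydroxy-2,4-bis(methoxymethoxy)-3-methylbenzaldehyde
Product: 6 (±)-2-(1-hydroxyprop-2-en-1-yl)-3,5-bis(methoxymethoxy)-4-methylphenol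
Conditions: CH2=CHMgBr (2.5 equiv), THF, −78 → 0 °C; aq. NH4Cl; used crude
Reagents that add atoms: vinylmagnesium bromide, C=C[Mg]Br
Why: Grignard 1,2-addition after the first equivalent has deprotonated the phenol; the racemic carbinol centre is removed in the next step.

**Step 5**
Reactants: 6 (±)-2-(1-hydroxyprop-2-en-1-yl)-3,5-bis(methoxymethoxy)-4-methylphenol
Product: 8 5,7-bis(methoxymethoxy)-6-methylchroman-4-one, via aryl vinyl ketone 7 (not isolated)
Conditions: activated MnO2 (15 equiv), CH2Cl2, rt; filter; DBU (10 mol%), CH2Cl2, rt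
Reagents that add atoms: none
Why: MnO2 oxidises the allylic-benzylic alcohol to the enone, and the ortho phenoxide closes ring C by intramolecular oxa-Michael addition (6-endo-trig).

**Step 6**
Reactants: 8 5,7-bis(methoxymethoxy)-6-methylchroman-4-one
Product: 10 (±)-3-bromo-5,7-bis(methoxymethoxy)-6-methylchroman-4-one, via silyl enol ether 9 (not isolated)
Conditions: LiN(SiMe3)2 (1.1 equiv), Me3SiCl (1.2 equiv), THF, −78 °C; then NBS (1.05 equiv), −78 → 0 °C
Reagents that add atoms: N-bromosuccinimide, O=C1CCC(=O)N1Br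
Why: Kinetic enolisation trapped as the silyl enol ether, which is far more nucleophilic than the arene, so electrophilic α-bromination takes C3 only; C3 is racemic here on purpose.

**Step 7**
Reactants: 11 4,6-dibromoresorcinol
Product: 12 1,5-dibromo-2,4-bis(methoxymethoxy)benzene
Conditions: NaH (2.4 equiv), MOMCl (2.4 equiv), DMF, 0 °C → rt
Reagents that add atoms: chloromethyl methyl ether (MOMCl), COCCl
Why: Williamson-type O-alkylation; the MOM groups are small, stable to aryllithium and arylzinc species, and do not migrate to carbon.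

**Step 8**
Reactants: 12 1,5-dibromo-2,4-bis(methoxymethoxy)benzene; 13 geranyl bromide
Product: 15 1-bromo-5-[(2E)-3,7-dimethylocta-2,6-dien-1-yl]-2,4-bis(methoxymethoxy)benzene, via aryllithium 14 (not isolated)
Conditions: n-BuLi (1.0 equiv), THF, −78 °C, 20 min; CuBr·SMe2 (1.0 equiv); then 13 (1.1 equiv), −78 → 0 °C
Reagents that add atoms: none
Why: Bromine–lithium exchange stops after one bromide because the aryl anion resists a second exchange, and the derived arylcopper substitutes geranyl bromide at its primary carbon (copper-mediated SN2 allylation) with the E alkene kept.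

**Step 9**
Reactants: 15 1-bromo-5-[(2E)-3,7-dimethylocta-2,6-dien-1-yl]-2,4-bis(methoxymethoxy)benzene; 10 (±)-3-bromo-5,7-bis(methoxymethoxy)-6-methylchroman-4-one
Product: 18 (3R)-3-{5-[(2E)-3,7-dimethylocta-2,6-dien-1-yl]-2,4-bis(methoxymethoxy)phenyl}-5,7-bis(methoxymethoxy)-6-methylchroman-4-one, via arylmagnesium bromide 16 (not isolated), via arylzinc iodide 17 (not isolated)
Conditions: 15 (1.4 equiv), Mg, LiCl, THF, rt; ZnI2, THF, 0 °C → rt; then 10 (1.0 equiv), NiCl2·glyme (5 mol%), 2,6-bis[(4R,5S)-4,5-diphenyl-4,5-dihydrooxazol-2-yl]pyridine (6.5 mol%), glyme/THF, −30 °C; pH 5 buffer quench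
Reagents that add atoms: none
Why: Proposed new method: bromoketone 10 acts as an enolonium equivalent, so C3 (a natural enolate carbon) is joined to the naturally nucleophilic resorcinol carbon delivered as arylzinc 17; the nickel–pybox catalyst abstracts bromine from both enantiomers of 10 to give one planar α-keto radical, and recombination and reductive elimination at the chiral aryl–nickel complex set C3, while the base-free −30 °C conditions keep the α-aryl ketone from racemising; the ligand antipode that gives 3R is an assumption to be confirmed on the first run (chiral HPLC/CD), with the mirror-image ligand used if the sense is opposite; the closest known reaction is the nickel/pybox-catalysed enantioconvergent Negishi α-arylation of racemic acyclic α-bromo ketones with ArZnI.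

**Step 10**
Reactants: 18 (3R)-3-{5-[(2E)-3,7-dimethylocta-2,6-dien-1-yl]-2,4-bis(methoxymethoxy)phenyl}-5,7-bis(methoxymethoxy)-6-methylchroman-4-one
Product: 19 (3R)-3-{5-[(2E)-3,7-dimethylocta-2,6-dien-1-yl]-2,4-dihydroxyphenyl}-5,7-dihydroxy-6-methylchroman-4-one (CNP0348256.1)
Conditions: HCl (1.25 M in MeOH), MeOH/THF, 0 → 30 °C, monitored; pH 5 buffer work-up
Reagents that add atoms: none
Why: Acid-catalysed acetal exchange (MOM methanolysis) frees the four phenols under mild, base-free conditions where enolisation at C3 and acid attack on the geranyl chain should be slow.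

**Compound list**
1 | 2-methylresorcinol (2-methylbenzene-1,3-diol) | Cc1c(O)cccc1O | starting material
2 | 1,3-bis(methoxymethoxy)-2-methylbenzene | COCOc1cccc(OCOC)c1C | intermediate
3 | 2-[3,5-bis(methoxymethoxy)-4-methylphenyl]-4,4,5,5-tetramethyl-1,3,2-dioxaborolane | COCOc1cc(B2OC(C)(C)C(C)(C)O2)cc(OCOC)c1C | intermediate
4 | 3,5-bis(methoxymethoxy)-4-methylphenol | COCOc1cc(O)cc(OCOC)c1C | intermediate
5 | 6-hydroxy-2,4-bis(methoxymethoxy)-3-methylbenzaldehyde | O=Cc1c(O)cc(OCOC)c(C)c1OCOC | intermediate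
6 | (±)-2-(1-hydroxyprop-2-en-1-yl)-3,5-bis(methoxymethoxy)-4-methylphenol | C=CC(O)c1c(O)cc(OCOC)c(C)c1OCOC | intermediate
7 | 1-[6-hydroxy-2,4-bis(methoxymethoxy)-3-methylphenyl]prop-2-en-1-one | C=CC(=O)c1c(O)cc(OCOC)c(C)c1OCOC | intermediate
8 | 5,7-bis(methoxymethoxy)-6-methylchroman-4-one | O=C1CCOc2cc(OCOC)c(C)c(OCOC)c12 | intermediate
9 | [5,7-bis(methoxymethoxy)-6-methyl-2H-chromen-4-yl]oxy(trimethyl)silane | C[Si](C)(C)OC1=CCOc2cc(OCOC)c(C)c(OCOC)c12 | intermediate
10 | (±)-3-bromo-5,7-bis(methoxymethoxy)-6-methylchroman-4-one | O=C1C(Br)COc2cc(OCOC)c(C)c(OCOC)c12 | intermediate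
11 | 4,6-dibromoresorcinol (4,6-dibromobenzene-1,3-diol) | Oc1cc(O)c(Br)cc1Br | starting material
12 | 1,5-dibromo-2,4-bis(methoxymethoxy)benzene | COCOc1cc(OCOC)c(Br)cc1Br | intermediate
13 | geranyl bromide ((2E)-1-bromo-3,7-dimethylocta-2,6-diene) | CC(C)=CCC/C(C)=C/CBr | starting material
14 | [5-bromo-2,4-bis(methoxymethoxy)phenyl]lithium | [Li]c1cc(Br)c(OCOC)cc1OCOC | intermediate
15 | 1-bromo-5-[(2E)-3,7-dimethylocta-2,6-dien-1-yl]-2,4-bis(methoxymethoxy)benzene | CC(C)=CCC/C(C)=C/Cc1cc(Br)c(OCOC)cc1OCOC | intermediate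
16 | {5-[(2E)-3,7-dimethylocta-2,6-dien-1-yl]-2,4-bis(methoxymethoxy)phenyl}magnesium bromide | CC(C)=CCC/C(C)=C/Cc1cc([Mg]Br)c(OCOC)cc1OCOC | intermediate
17 | {5-[(2E)-3,7-dimethylocta-2,6-dien-1-yl]-2,4-bis(methoxymethoxy)phenyl}zinc iodide | CC(C)=CCC/C(C)=C/Cc1cc([Zn]I)c(OCOC)cc1OCOC | intermediate
18 | (3R)-3-{5-[(2E)-3,7-dimethylocta-2,6-dien-1-yl]-2,4-bis(methoxymethoxy)phenyl}-5,7-bis(methoxymethoxy)-6-methylchroman-4-one | CC(C)=CCC/C(C)=C/Cc1cc([C@@H]2COc3cc(OCOC)c(C)c(OCOC)c3C2=O)c(OCOC)cc1OCOC | intermediate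
19 | (3R)-3-{5-[(2E)-3,7-dimethylocta-2,6-dien-1-yl]-2,4-dihydroxyphenyl}-5,7-dihydroxy-6-methylchroman-4-one | CC(C)=CCC/C(C)=C/Cc1cc([C@@H]2COc3cc(O)c(C)c(O)c3C2=O)c(O)cc1O | target

**Step count**
Total steps: 10 (1–6 bromoketone, 7–8 aryl bromide, 9 coupling, 10 deprotection).
Longest linear sequence: 8 (steps 1–6, 9, 10).

**Three steps most likely to fail**

Step 9 (key coupling). A cyclic 3-bromochromanone and an ortho-alkoxy arylzinc are outside the documented scope of this coupling. The C3–nickel species could lose β-hydride or β-aryloxide (chromone or ring-opened enone), be reduced back to 8, or couple with low ee. Fallback: it sets out from 10 and 17 (17 made from 15 as in step 9) and comes back at 18. The same bond is made without asking the coupling catalyst for stereocontrol: 17 and 10 are joined with an achiral, more active catalyst (NiCl2·glyme, 4,4′-di-tert-butyl-2,2′-bipyridine, THF/DMA, 0 °C → rt) to give the racemic tetra-MOM isoflavanone F1. F1 is converted with LiN(SiMe3)2/Me3SiCl at −78 °C into its trimethylsilyl enol ether F2. F2 is then protonated enantioselectively with a catalytic BINOL-derived N-triflyl thiophosphoramide and phenol as stoichiometric proton source (toluene, low temperature), which sets C3 and returns 18.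

Step 10 (global MOM removal). Acid may cyclise the geranyl chain onto the 4′-OH, add methanol to the alkenes, or enolise C3 and erode ee. Fallback: it sets out from 8 and 11 (with 13) and comes back at 19, replacing all four MOM groups by silyl ethers so the last step uses fluoride instead of acid.
- Ring A side: 8 is stripped with HCl/MeOH at 50 °C (no stereocentre or alkene present) to 5,7-dihydroxy-6-methylchroman-4-one F3. F3 is silylated (TBSOTf, 2,6-lutidine, CH2Cl2) to 5,7-bis(tert-butyldimethylsilyloxy)-6-methylchroman-4-one F4. F4 is brominated as in step 6 through the trimethylsilyl enol ether F5 to the racemic 3-bromo ketone F6.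
- Ring B side: 11 is silylated (TBSCl, imidazole, DMF) to 1,5-dibromo-2,4-bis(tert-butyldimethylsilyloxy)benzene F7. n-BuLi at −78 °C gives the aryllithium F8, which is trapped at once with CuBr·SMe2 and 13 (to outrun O→C silyl migration) to give the geranylated aryl bromide F9. Mg/LiCl and then ZnI2 give the arylmagnesium bromide F10 and the arylzinc iodide F11.
- Endgame: F11 is coupled with F6 under the step 9 conditions to the (3R)-tetra-TBS isoflavanone F12. HF·pyridine in THF/pyridine at 0 °C then gives 19.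

Step 5 (oxidation and ring C closure). Vinyl ketone 7 may polymerise, or the electron-rich phenol may be over-oxidised by MnO2, before the oxa-Michael closure. Fallback: it sets out from 5 and comes back at 8, closing ring C at the alkyne oxidation level so no free vinyl ketone is formed. HC≡CMgBr (2.5 equiv, THF, 0 °C) adds to 5 to give the propargylic alcohol F13. MnO2 oxidises it to the aryl ethynyl ketone F14, which closes with Et2NH (6-endo-dig oxa-Michael) to the chromone F15. Hydrogenation of the C2–C3 double bond (H2, Pd/C, EtOAc, stopped at one equivalent) gives 8.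

**Further compounds**
F1 | step 9 | (±)-3-{5-[(2E)-3,7-dimethylocta-2,6-dien-1-yl]-2,4-bis(methoxymethoxy)phenyl}-5,7-bis(methoxymethoxy)-6-methylchroman-4-one | CC(C)=CCC/C(C)=C/Cc1cc(C2COc3cc(OCOC)c(C)c(OCOC)c3C2=O)c(OCOC)cc1OCOC
F2 | step 9 | {3-{5-[(2E)-3,7-dimethylocta-2,6-dien-1-yl]-2,4-bis(methoxymethoxy)phenyl}-5,7-bis(methoxymethoxy)-6-methyl-2H-chromen-4-yl}oxy(trimethyl)silane | CC(C)=CCC/C(C)=C/Cc1cc(C2=C(O[Si](C)(C)C)c3c(OCOC)c(C)c(OCOC)cc3OC2)c(OCOC)cc1OCOC
F3 | step 10 | 5,7-dihydroxy-6-methylchroman-4-one | O=C1CCOc2cc(O)c(C)c(O)c12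
F4 | step 10 | 5,7-bis(tert-butyldimethylsilyloxy)-6-methylchroman-4-one | O=C1CCOc2cc(O[Si](C)(C)C(C)(C)C)c(C)c(O[Si](C)(C)C(C)(C)C)c12
F5 | step 10 | [5,7-bis(tert-butyldimethylsilyloxy)-6-methyl-2H-chromen-4-yl]oxy(trimethyl)silane | C[Si](C)(C)OC1=CCOc2cc(O[Si](C)(C)C(C)(C)C)c(C)c(O[Si](C)(C)C(C)(C)C)c12
F6 | step 10 | (±)-3-bromo-5,7-bis(tert-butyldimethylsilyloxy)-6-methylchroman-4-one | O=C1C(Br)COc2cc(O[Si](C)(C)C(C)(C)C)c(C)c(O[Si](C)(C)C(C)(C)C)c12
F7 | step 10 | 1,5-dibromo-2,4-bis(tert-butyldimethylsilyloxy)benzene | CC(C)(C)[Si](C)(C)Oc1cc(O[Si](C)(C)C(C)(C)C)c(Br)cc1Br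
F8 | step 10 | [5-bromo-2,4-bis(tert-butyldimethylsilyloxy)phenyl]lithium | [Li]c1cc(Br)c(O[Si](C)(C)C(C)(C)C)cc1O[Si](C)(C)C(C)(C)C
F9 | step 10 | 1-bromo-5-[(2E)-3,7-dimethylocta-2,6-dien-1-yl]-2,4-bis(tert-butyldimethylsilyloxy)benzene | CC(C)=CCC/C(C)=C/Cc1cc(Br)c(O[Si](C)(C)C(C)(C)C)cc1O[Si](C)(C)C(C)(C)C
F10 | step 10 | {5-[(2E)-3,7-dimethylocta-2,6-dien-1-yl]-2,4-bis(tert-butyldimethylsilyloxy)phenyl}magnesium bromide | CC(C)=CCC/C(C)=C/Cc1cc([Mg]Br)c(O[Si](C)(C)C(C)(C)C)cc1O[Si](C)(C)C(C)(C)C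
F11 | step 10 | {5-[(2E)-3,7-dimethylocta-2,6-dien-1-yl]-2,4-bis(tert-butyldimethylsilyloxy)phenyl}zinc iodide | CC(C)=CCC/C(C)=C/Cc1cc([Zn]I)c(O[Si](C)(C)C(C)(C)C)cc1O[Si](C)(C)C(C)(C)C
F12 | step 10 | (3R)-3-{5-[(2E)-3,7-dimethylocta-2,6-dien-1-yl]-2,4-bis(tert-butyldimethylsilyloxy)phenyl}-5,7-bis(tert-butyldimethylsilyloxy)-6-methylchroman-4-one | CC(C)=CCC/C(C)=C/Cc1cc([C@@H]2COc3cc(O[Si](C)(C)C(C)(C)C)c(C)c(O[Si](C)(C)C(C)(C)C)c3C2=O)c(O[Si](C)(C)C(C)(C)C)cc1O[Si](C)(C)C(C)(C)C
F13 | step 5 | (±)-2-(1-hydroxyprop-2-yn-1-yl)-3,5-bis(methoxymethoxy)-4-methylphenol | C#CC(O)c1c(O)cc(OCOC)c(C)c1OCOC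
F14 | step 5 | 1-[6-hydroxy-2,4-bis(methoxymethoxy)-3-methylphenyl]prop-2-yn-1-one | C#CC(=O)c1c(O)cc(OCOC)c(C)c1OCOC
F15 | step 5 | 5,7-bis(methoxymethoxy)-6-methyl-4H-chromen-4-one | O=c1ccoc2cc(OCOC)c(C)c(OCOC)c12
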